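I counted in percentage points of the substrate charged, and the four new flasks were to be judged in that unit at the end of 8.0 min.

| setting | beta | gamma | alpha | green | red | blue | ochre |
|---|---|---|---|---|---|---|---|
| substrate | 0.050 M | 0.050 M | 0.10 M | 0.050 M | 0.050 M | 0.050 M | 0.050 M |
| partner | 0.037 M | 0.15 M | 0.075 M | 0.0750 M | 0.0750 M | 0.0750 M | 0.0750 M |
| free catalyst | 50 µM | 50 µM | 50 µM | 50 µM | 50 µM | 50 µM | 50 µM |
| temperature | 5 °C | 48 °C | 5 °C | 60 °C | 35 °C | 85 °C | 10 °C |
| remark | run made earlier | run made earlier | run made earlier |  |  |  |  |
| time |  |  |  | 8.0 min | 8.0 min | 8.0 min | 8.0 min |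

| run | time / min | target / % | substrate / % |
|---|---|---|---|
| beta | 8.00 | 2.7 | 18.8 |
| beta | 15.0 | 9.4 | 1.8 |
| beta | 30.0 | 20.4 | 0 |
| beta | 50.0 | 33.7 | 1.8 |
| beta | 90.0 | 47.1 | 1.1 |
| gamma | 0.833 | 12.5 | 6.1 |
| gamma | 2.00 | 35.1 | 1.0 |
| gamma | 4.00 | 57.9 | 0 |
| gamma | 5.00 | 67.2 | 0 |
| gamma | 10.0 | 92.4 | 0 |
| alpha | 8.00 | 5.3 | 19.7 |
| alpha | 25.0 | 22.7 | 1.6 |
| alpha | 50.0 | 40.5 | 0 |
| alpha | 80.0 | 52.4 | 0 |
| alpha | 90.0 | 57.5 | 0 |

(standard deviation of a reading: 1 percentage point)

- a reading or a percentage of target counts all its forms, free or not
- a reading of substrate is of its free form alone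

1. the best flask by amount of target, in percent of the substrate charged; "all alike" if 1.5 percentage points covers them all (green / red / blue / ochre / all alike)
2. amount of target at the end, in percent of the substrate charged, green
3. amount of target at the end, in percent of the substrate charged, red
4. amount of target at the end, in percent of the substrate charged, blue
5. amount of target at the end, in percent of the substrate charged, ochre

I took each target to use one substrate and one partner. I therefore wrote the balance of the smaller charge and defined Y as the smaller of the two charges divided by the substrate charged, the ceiling on target. In blue the substrate is the limiting reagent, 0.050 M against 0.0750 M of partner, so Y = 100%. That was my first way to blue's number, and it used no rate.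

My second way used the readings. I defined the gap G as Y minus the target and the substrate read, which is the part still owed. In gamma, where Y is 100%, G fell from 63.9% at 2.00 min to 7.60% at 10.0 min. Treated as a pseudo-first-order decay, that gave a constant k = 0.266 min⁻¹. Applied to blue for 8.0 min, this k gave 88.1% of target, so the two ways parted by 12 percentage points.

To find which one cheated, I took the same gap in alpha, where Y is 75.0% and the temperature is 5 °C. There k read 0.0164 min⁻¹, so gamma's constant was larger by a factor of 16.2. Some of that factor may belong to gamma's partner, twice alpha's, or to alpha's larger substrate charge, so I could not give it all to temperature, but gamma stood at 48 °C and blue stands at 85 °C. I judged that the second way cheated by carrying a colder constant into a hotter flask. I committed to blue, the hottest, as the best flask, close under Y.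

The forecast named blue as best, with 93% for green, 50% for red, 99% for blue and 8% for ochre, and it added: “85 °C is an extrapolation, so blue stays uncertain”.

The flasks gave 92.0% in green, 50.5% in red, 99.9% in blue and 10.7% in ochre, so the best was blue.

    free catalyst + open intermediate ⇌ catalyst intermediate (K = 14.0 L mol⁻¹, k = 54.0 L mol⁻¹ s⁻¹, Ea = 41.0 kJ mol⁻¹, ΔH = 7.00 kJ mol⁻¹)
    substrate + free catalyst → free catalyst + open intermediate (k = 607 L mol⁻¹ s⁻¹, Ea = 48.0 kJ mol⁻¹)
    partner + catalyst intermediate → free catalyst + target (k = 135 L mol⁻¹ s⁻¹, Ea = 44.0 kJ mol⁻¹)
    substrate + target ⇌ idle adduct, settled at all times (K = 25.0 L mol⁻¹, ΔH = 42.0 kJ mol⁻¹)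
    (constants at 35 °C)

At 8.00 min blue still held 0.0588% of the substrate charged as open intermediate, and 33.4% of its own partner charge remained. The neighbouring flask, blue with 0.030 M of partner, has Y = 60.0%. That flask gave 60.0% of target, with 0% of its partner left.

Readings and results are simulated with constants of no real substance.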